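**Retrosynthetic overview**
- Numbering (daucane): C1 quaternary fusion carbon bearing the C15 methyl, C2/C3 CH2, C4 carbinol bearing isopropyl, C5 fusion CH, C6 ester carbinol, C7 CH2, C8 bearing the C14 methyl, C9 =CH, C10 ketone. Ring A is the cyclopentane, ring B the cycloheptene, and β is the face of C15.
- Endgame: C14 and the C10 ketone come last, by alkylative 1,3-carbonyl transposition of the C8 enone 20. The ester and 6α-O come from a C6 ketone by reduction directed by the 4β-OH.
- Key disconnection: ring B of 15 is cut at C7–C8 and C10–C1. This gives the enolate of acetylcyclopentene 6 (C7–C6–C5=C1) and acryloylsilane 10 (C8–C9=C10).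
- Enabling feature: in ring B the oxygenated C6 and C8 flank C7. At the enol level C5=C6 and C8=C9 form a cyclohepta-1,4-diene whose saturated C10–C1 edge carries the quaternary carbon. That is the retron of the Cope rearrangement of a cis-dialkenylcyclopropanolate (ring C6–C7–C8).
- Ring order: ring A first, by C=C cleavage of the cyclohexene of (S)-terpinen-4-ol (C4 kept) and aldol ring contraction. Ring B second, in the key step.

Key step: step 7

Assumption: (S)-(+)-terpinen-4-ol is used as the single enantiomer; it supplies C4, from which C1, C5 and C6 are relayed.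

**Route**

Step 1
Reactants: 1 (S)-(+)-terpinen-4-ol
Product: 2 (S)-terpinen-4-yl trimethylsilyl ether
Conditions: Me3SiOTf, Et3N, CH2Cl2, 0 °C
Reagents that add atoms: trimethylsilyl triflate, C[Si](C)(C)OS(=O)(=O)C(F)(F)F
Why: O-silylation of the hindered tertiary alcohol with the silyl triflate blocks retro-aldol cleavage of the β-oxygenated aldehyde made in step 2 and leaves C4 untouched.

Step 2
Reactants: 2 (S)-terpinen-4-yl trimethylsilyl ether
Product: 3 (3S)-6-oxo-3-(propan-2-yl)-3-(trimethylsilyloxy)heptanal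
Conditions: O3, CH2Cl2, −78 °C; Me2S, −78 °C to rt
Reagents that add atoms: ozone, [O-][O+]=O
Why: Criegee ozonolysis with reductive work-up cleaves the only C=C bond of the cheap cyclohexene, so the skeleton is opened to a 1,6-keto aldehyde while the C4 stereocentre is kept.

Step 3
Reactants: 3 (3S)-6-oxo-3-(propan-2-yl)-3-(trimethylsilyloxy)heptanal
Product: 4 (5R)-2-methyl-5-(propan-2-yl)-5-(trimethylsilyloxy)cyclopent-1-ene-1-carbaldehyde
Conditions: dibenzylammonium trifluoroacetate (0.3 equiv), benzene, 45 °C
Reagents that add atoms: none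
Why: Intramolecular aldol condensation under enamine catalysis, in which only the aldehyde forms the enamine, its α-carbon (C5) attacks the methyl ketone in a 5-(enolexo)-exo-trig closure and loss of water gives ring A, the same ring contraction that is standard for limonene-derived 1,6-keto aldehydes.

Step 4
Reactants: 4 (5R)-2-methyl-5-(propan-2-yl)-5-(trimethylsilyloxy)cyclopent-1-ene-1-carbaldehyde
Product: 5 1-[(5R)-2-methyl-5-(propan-2-yl)-5-(trimethylsilyloxy)cyclopent-1-en-1-yl]ethan-1-ol (both carbinol epimers)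
Conditions: MeMgBr, THF, −78 °C; aq. NH4Cl
Reagents that add atoms: methylmagnesium bromide, C[Mg]Br
Why: Grignard 1,2-addition to the enal brings in C7, and the new carbinol centre is irrelevant because it is oxidised in step 5.

Step 5
Reactants: 5 1-[(5R)-2-methyl-5-(propan-2-yl)-5-(trimethylsilyloxy)cyclopent-1-en-1-yl]ethan-1-ol
Product: 6 1-[(5R)-2-methyl-5-(propan-2-yl)-5-(trimethylsilyloxy)cyclopent-1-en-1-yl]ethan-1-one
Conditions: MnO2 (excess), CH2Cl2, rt
Reagents that add atoms: none
Why: Neutral MnO2 oxidation of the allylic alcohol gives the alkenyl methyl ketone without touching the acid-labile tertiary silyl ether.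

Step 6
Reactants: 7 methoxyallene
Product: 10 1-[tert-butyl(dimethyl)silyl]prop-2-en-1-one, via 1-lithio-1-methoxyallene 8 (not isolated), via silylated methoxyallene 9 (not isolated)
Conditions: n-BuLi, THF, −78 °C; t-BuMe2SiCl, −78 °C to 0 °C; 1 M HCl (cat.), THF/H2O, 0 °C
Reagents that add atoms: tert-butyldimethylsilyl chloride, CC(C)(C)[Si](C)(C)Cl; water, O
Why: α-Lithiation of an alkoxyallene, C-silylation and hydrolysis of the allenyl ether (protonation at the central carbon) is the standard entry to α,β-unsaturated acylsilanes.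

Step 7
Reactants: 6 1-[(5R)-2-methyl-5-(propan-2-yl)-5-(trimethylsilyloxy)cyclopent-1-en-1-yl]ethan-1-one; 10 1-[tert-butyl(dimethyl)silyl]prop-2-en-1-one
Product: 15 trans-fused 8-(tert-butyldimethylsilyloxy)-4β-(trimethylsilyloxy)-14-nordauc-8-en-6-one, via lithium dienolate 11 (not isolated), via adduct alkoxide 12 (not isolated), via cyclopropanolate 13 (not isolated), via bicyclic enolate 14 (not isolated)
Conditions: LiN(iPr)2 (1.05 equiv), THF, −80 °C; 10, −80 to −20 °C; AcOH (1.1 equiv), −80 °C
Reagents that add atoms: none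
Why: This is the Brook-rearrangement-mediated [3+4] annulation of an acryloylsilane with an alkenyl methyl ketone enolate: C7 of 11 adds 1,2 to the acylsilane carbonyl (C7–C8 bond, 12), the 1,2-Brook shift moves silicon from C8 to oxygen while the emerging C8 carbanion closes 3-exo-trig onto the C6 ketone to give the cis-dialkenylcyclopropanolate 13, and its alkoxide-accelerated Cope rearrangement through the obligatory boat breaks C6–C8 and forms C10–C1 (14). Ring B is therefore closed by a [3,3]-sigmatropic expansion of a three-membered ring to a cyclohepta-1,4-diene and not by an end-to-end cyclisation, which is why the tetrasubstituted C5=C1 bond can deliver the quaternary C1 below 0 °C. For C1, the boat places the C6–OLi group next to C4 on the face opposite to the breaking C6–C8 bond; there it avoids the isopropyl group and lies beside the small, lithium-binding O4, and since cyclopropanolate formation is reversible the rearrangement that puts C10 on the α face (syn to isopropyl, anti to O4) should drain the equilibrium. For C5, enolate 14 should be protonated at −80 °C from the α face, because the β face of C5 is flanked by the C15 methyl and the OSiMe3 group, and no base is present afterwards, so the C8=C9 enol ether cannot slip into conjugation with C6. The step needs kinetic α′-deprotonation at the acetyl methyl (LiN(iPr)2, −80 °C) and 1,2- rather than 1,4-addition (a lithium enolate meeting the very electrophilic acylsilane carbonyl), and it releases the two carbonyl carbons already differentiated, C6 as ketone and C8 as silyl enol ether.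

Step 8
Reactants: 15 trans-fused 8-(tert-butyldimethylsilyloxy)-4β-(trimethylsilyloxy)-14-nordauc-8-en-6-one
Product: 17 8-(tert-butyldimethylsilyloxy)-14-nordauc-8-ene-4β,6α-diol, via 4β-hydroxy ketone 16 (not isolated)
Conditions: citric acid (cat.), MeOH, 0 °C; concentrate; Me4NBH(OAc)3, MeCN/AcOH, −30 °C
Reagents that add atoms: none
Why: SiMe3 is methanolysed far faster than the bulky tert-butyldimethylsilyl enol ether, and in the Evans–Saksena reduction the borohydride exchanges onto the 4β-OH and delivers hydride intramolecularly to the β face of the C6 ketone, which sets the 6α-OH (1,3-anti).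

Step 9
Reactants: 17 8-(tert-butyldimethylsilyloxy)-14-nordauc-8-ene-4β,6α-diol; 18 3,4,5-trimethoxybenzoyl chloride
Product: 19 6α-(3,4,5-trimethoxybenzoyloxy)-8-(tert-butyldimethylsilyloxy)-14-nordauc-8-en-4β-ol
Conditions: Et3N, DMAP (cat.), CH2Cl2, 0 °C to rt
Reagents that add atoms: none
Why: DMAP-catalysed acylation takes the secondary 6-OH and leaves the tertiary 4-OH free for steric reasons.

Step 10
Reactants: 19 6α-(3,4,5-trimethoxybenzoyloxy)-8-(tert-butyldimethylsilyloxy)-14-nordauc-8-en-4β-ol
Product: 20 6α-(3,4,5-trimethoxybenzoyloxy)-4β-hydroxy-14-nordauc-9-en-8-one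
Conditions: Pd(OAc)2 (1.0 equiv), MeCN, 40 °C
Reagents that add atoms: none
Why: Saegusa–Ito oxidation, in which divalent palladium attacks C9 of the silyl enol ether and β-hydride elimination can only use a C10–H, so the C9=C10 enone forms regiospecifically under neutral conditions that spare the β-acyloxy ketone.

Step 11
Reactants: 20 6α-(3,4,5-trimethoxybenzoyloxy)-4β-hydroxy-14-nordauc-9-en-8-one
Product: 21 6α-(3,4,5-trimethoxybenzoyloxy)dauc-9-ene-4β,8-diol (both C8 epimers)
Conditions: CeCl3 (dried), MeLi (2.5 equiv each), THF, −78 °C; aq. NH4Cl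
Reagents that add atoms: methyllithium, [Li]C
Why: The weakly basic, oxophilic organocerium reagent adds 1,2 to the enone at −78 °C faster than it attacks the hindered aryl ester or triggers E1cB loss of the benzoate, and the C8 configuration does not matter.

Step 12
Reactants: 21 6α-(3,4,5-trimethoxybenzoyloxy)dauc-9-ene-4β,8-diol
Product: 22 target, 6α-(3,4,5-trimethoxybenzoyloxy)-4β-hydroxydauc-8-en-10-one (CNP0218356.1)
Conditions: pyridinium chlorochromate C5H5NH[CrO3Cl] (3 equiv), 4 Å molecular sieves, CH2Cl2, rt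
Reagents that add atoms: pyridinium chlorochromate, [O-][Cr](=O)(=O)Cl.c1cc[nH+]cc1
Why: Babler–Dauben oxidative transposition, in which the tertiary allylic chromate ester shifts [3,3] to C10 and is oxidised there to the C8=C9–C10 enone, both C8 epimers converge and the non-allylic tertiary 4-OH is inert.

**Compound list**
1 | (S)-(+)-terpinen-4-ol, (1S)-4-methyl-1-(propan-2-yl)cyclohex-3-en-1-ol | CC1=CC[C@](O)(C(C)C)CC1 | starting material
2 | (S)-terpinen-4-yl trimethylsilyl ether | CC1=CC[C@](O[Si](C)(C)C)(C(C)C)CC1 | intermediate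
3 | (3S)-6-oxo-3-(propan-2-yl)-3-(trimethylsilyloxy)heptanal | O=CC[C@](O[Si](C)(C)C)(C(C)C)CCC(C)=O | intermediate
4 | (5R)-2-methyl-5-(propan-2-yl)-5-(trimethylsilyloxy)cyclopent-1-ene-1-carbaldehyde | O=CC1=C(C)CC[C@@]1(O[Si](C)(C)C)C(C)C | intermediate
5 | 1-[(5R)-2-methyl-5-(propan-2-yl)-5-(trimethylsilyloxy)cyclopent-1-en-1-yl]ethan-1-ol, both carbinol epimers | CC(O)C1=C(C)CC[C@@]1(O[Si](C)(C)C)C(C)C | intermediate
6 | 1-[(5R)-2-methyl-5-(propan-2-yl)-5-(trimethylsilyloxy)cyclopent-1-en-1-yl]ethan-1-one | CC(=O)C1=C(C)CC[C@@]1(O[Si](C)(C)C)C(C)C | intermediate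
7 | methoxyallene (1-methoxypropa-1,2-diene) | C=C=COC | starting material
8 | 1-lithio-1-methoxyallene | [Li]C(OC)=C=C | intermediate
9 | tert-butyl(1-methoxypropa-1,2-dien-1-yl)dimethylsilane | C=C=C(OC)[Si](C)(C)C(C)(C)C | intermediate
10 | 1-[tert-butyl(dimethyl)silyl]prop-2-en-1-one | C=CC(=O)[Si](C)(C)C(C)(C)C | intermediate
11 | lithium cross-conjugated dienolate of 6 | [Li+].C=C([O-])C1=C(C)CC[C@@]1(O[Si](C)(C)C)C(C)C | intermediate
12 | lithium alkoxide from 1,2-addition of 11 to 10 (C8 epimers) | [Li+].C=CC([O-])([Si](C)(C)C(C)(C)C)CC(=O)C1=C(C)CC[C@@]1(O[Si](C)(C)C)C(C)C | intermediate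
13 | lithium cis-2-ethenyl-2-(tert-butyldimethylsilyloxy)-1-(cyclopentenyl)cyclopropan-1-olate | [Li+].C=C[C@@]1(O[Si](C)(C)C(C)(C)C)C[C@@]1([O-])C2=C(C)CC[C@@]2(O[Si](C)(C)C)C(C)C | intermediate
14 | lithium C5=C6 enolate of 15 | [Li+].[O-]C1=C2[C@](O[Si](C)(C)C)(C(C)C)CC[C@]2(C)CC=C(O[Si](C)(C)C(C)(C)C)C1 | intermediate
15 | 8-(tert-butyldimethylsilyloxy)-4β-(trimethylsilyloxy)-14-nordauc-8-en-6-one (1β-CH3, 5α-H, 4α-isopropyl) | O=C1CC(O[Si](C)(C)C(C)(C)C)=CC[C@@]2(C)CC[C@@](O[Si](C)(C)C)(C(C)C)[C@H]12 | intermediate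
16 | 8-(tert-butyldimethylsilyloxy)-4β-hydroxy-14-nordauc-8-en-6-one | O=C1CC(O[Si](C)(C)C(C)(C)C)=CC[C@@]2(C)CC[C@@](O)(C(C)C)[C@H]12 | intermediate
17 | 8-(tert-butyldimethylsilyloxy)-14-nordauc-8-ene-4β,6α-diol | O[C@H]1CC(O[Si](C)(C)C(C)(C)C)=CC[C@@]2(C)CC[C@@](O)(C(C)C)[C@H]12 | intermediate
18 | 3,4,5-trimethoxybenzoyl chloride | COc1cc(C(=O)Cl)cc(OC)c1OC | starting material
19 | 6α-(3,4,5-trimethoxybenzoyloxy)-8-(tert-butyldimethylsilyloxy)-14-nordauc-8-en-4β-ol | COc1cc(C(=O)O[C@H]2CC(O[Si](C)(C)C(C)(C)C)=CC[C@@]3(C)CC[C@@](O)(C(C)C)[C@H]23)cc(OC)c1OC | intermediate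
20 | 6α-(3,4,5-trimethoxybenzoyloxy)-4β-hydroxy-14-nordauc-9-en-8-one | COc1cc(C(=O)O[C@H]2CC(=O)C=C[C@@]3(C)CC[C@@](O)(C(C)C)[C@H]23)cc(OC)c1OC | intermediate
21 | 6α-(3,4,5-trimethoxybenzoyloxy)dauc-9-ene-4β,8-diol, both C8 epimers | COc1cc(C(=O)O[C@H]2CC(C)(O)C=C[C@@]3(C)CC[C@@](O)(C(C)C)[C@H]23)cc(OC)c1OC | intermediate
22 | 6α-(3,4,5-trimethoxybenzoyloxy)-4β-hydroxydauc-8-en-10-one (CNP0218356.1) | COc1cc(C(=O)O[C@H]2CC(C)=CC(=O)[C@@]3(C)CC[C@@](O)(C(C)C)[C@H]23)cc(OC)c1OC | target

**Step count**
- Total steps: 12.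
- Longest linear sequence: 11 (steps 1–5 and 7–12).

**Steps most likely to fail**

Step 7.
- Risk: enolate 14 may be protonated at C5 from the β face, giving the cis-fused ketone. This cannot be repaired later with base, because the more acidic C7 protons would let the C8=C9 enol ether move into conjugation. Conjugate addition to the unsubstituted acryloylsilane would also cost material.
- Fallback: it sets out from 6 and 10. The annulation is run as before, but 14 is trapped in the flask with allyl chloroformate to give the allyl enol carbonate F1. Palladium-catalysed decarboxylative protonation then places the C5 hydrogen under ligand control in a neutral medium (Pd(OAc)2, t-Bu-PHOX of the matched handedness, HCO2H, dioxane, 40 °C). The sequence comes back to the route at 15.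

Step 3.
- Risk: the silyloxy group may be lost by β-elimination from the enamine or iminium ion. Alternatively SiMe3 may be lost and retro-aldol cleavage may follow before the slow attack on the methyl ketone.
- Fallback: it sets out from 3 and avoids amine catalysis altogether. The aldehyde alone is converted with t-BuMe2SiOTf/Et3N at −78 °C into the aldehyde silyl enol ether F2. An intramolecular Mukaiyama aldol addition to the ketone (BF3·OEt2, CH2Cl2, −78 °C) closes ring A as the β-hydroxy aldehyde F3. Only the new free tertiary alcohol is then dehydrated with the Burgess reagent, and the sequence comes back at 4.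

Step 11.
- Risk: the trimethoxybenzoate may be lost from the β-acyloxy ketone by E1cB elimination, or the ester may be attacked during methyl addition.
- Fallback: it sets out from 19 and never makes a C8 ketone. The silyl enol ether is converted with nonafluorobutanesulfonyl fluoride and catalytic Bu4NF into the alkenyl nonaflate F4. Suzuki–Miyaura methylation (trimethylboroxine, Pd(dppf)Cl2, K2CO3, dioxane) gives the C8-methyl alkene F5. Allylic oxidation at C10, the ring CH2 on the CH end of the trisubstituted alkene (Rh2(cap)4, t-BuOOH), comes back at 22.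

**Further compounds**
F1 | step 7 | allyl enol carbonate of 15 (C5=C6) | C=CCOC(=O)OC1=C2[C@](O[Si](C)(C)C)(C(C)C)CC[C@]2(C)CC=C(O[Si](C)(C)C(C)(C)C)C1
F2 | step 3 | (3R)-1-(tert-butyldimethylsilyloxy)-3-(propan-2-yl)-3-(trimethylsilyloxy)hept-1-en-6-one, E/Z mixture | CC(C)(C)[Si](C)(C)OC=C[C@](O[Si](C)(C)C)(C(C)C)CCC(C)=O
F3 | step 3 | (5R)-2-hydroxy-2-methyl-5-(propan-2-yl)-5-(trimethylsilyloxy)cyclopentane-1-carbaldehyde, epimers at C1 and C2 | O=CC1C(C)(O)CC[C@@]1(O[Si](C)(C)C)C(C)C
F4 | step 11 | C8 alkenyl nonaflate of 6α-(3,4,5-trimethoxybenzoyloxy)-14-nordauc-8-en-4β-ol | COc1cc(C(=O)O[C@H]2CC(OS(=O)(=O)C(F)(F)C(F)(F)C(F)(F)C(F)(F)F)=CC[C@@]3(C)CC[C@@](O)(C(C)C)[C@H]23)cc(OC)c1OC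
F5 | step 11 | 6α-(3,4,5-trimethoxybenzoyloxy)dauc-8-en-4β-ol | COc1cc(C(=O)O[C@H]2CC(C)=CC[C@@]3(C)CC[C@@](O)(C(C)C)[C@H]23)cc(OC)c1OC
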